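**Strategy.** The cyclohexene ring (carotenoid numbering: C1 = CMe2, C2 and C6 = stereocentres) is closed across C6–C1 and C4=C5 in one photoredox operation. A carboxylate on C1 is oxidised to a tertiary radical that adds to C6 of a vinylphosphonium, and the ylide so formed olefinates the C4 aldehyde. The step exploits the gem-dimethyl carbon C1 as a radical site, the trisubstituted ring alkene C4=C5 as a Wittig retron, and the cis-1,3 arms on C2 and C6, which the acyclic precursor ties together as an ester that becomes a temporary seven-membered lactone. Lactone cleavage gives both side-chain handles; Wittig couplings with C10-dialdehyde build the polyene.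

Key step: step 8

Assumption: polyene double bonds that form as E/Z mixtures (Wittig, HWE, phosphonium salt formation) are equilibrated to the all-E isomers by iodine or heat, as is usual for carotenoids; the E-enriched commercial C5 phosphonates and all-E C10-dialdehyde are used.

**Ring half**

Step 1
Reactants: 1 but-2-yn-1-ol
Product: 2 (2Z)-3-iodobut-2-en-1-ol
Conditions: Red-Al, THF, 0 °C to rt; then I2, −78 to 0 °C
Reagents that add atoms: iodine, II
Why: Hydroxyl-directed trans-hydroalumination of the propargylic alcohol places aluminium on C3, and iodinolysis with retention should give the (Z)-3-iodo allylic alcohol.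

Step 2
Reactants: 2 (2Z)-3-iodobut-2-en-1-ol
Product: 3 [(2Z)-4-hydroxybut-2-en-2-yl]triphenylphosphonium tetrafluoroborate
Conditions: PPh3 (1.1 equiv), Pd(PPh3)4 (3 mol%), PhMe, 90 °C; then aq. NaBF4/CH2Cl2
Reagents that add atoms: triphenylphosphine, c1ccc(cc1)P(c1ccccc1)c1ccccc1; sodium tetrafluoroborate, [Na+].F[B-](F)(F)F
Why: Palladium-catalysed quaternisation of PPh3 by a vinyl iodide (oxidative addition, C–P reductive elimination) should proceed with retention and leave the free allylic alcohol untouched; exchange to BF4− removes oxidisable iodide before the ozonolysis.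

Step 3
Reactants: 4 penta-1,4-diene; 5 methyl acrylate
Product: 6 methyl (2E)-hexa-2,5-dienoate
Conditions: Hoveyda–Grubbs II (2 mol%), 1,4-benzoquinone (10 mol%), 4 (4 equiv), CH2Cl2, 40 °C
Reagents that add atoms: none
Why: Olefin cross metathesis of a terminal alkene with an acrylate is E-selective; excess diene limits double metathesis and benzoquinone suppresses Ru–H migration of the skipped diene.

Step 4
Reactants: 6 methyl (2E)-hexa-2,5-dienoate
Product: 7 dimethyl (3R)-2,2-dimethyl-3-(prop-2-en-1-yl)pentanedioate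
Conditions: Me2C=C(OMe)OSiMe3 (1.5 equiv), chiral imidodiphosphorimidate (IDPi) catalyst (2 mol%), PhMe, −40 °C; then 1 M HCl/THF
Reagents that add atoms: 1-methoxy-2-methyl-1-(trimethylsilyloxy)prop-1-ene, COC(O[Si](C)(C)C)=C(C)C
Why: Catalytic asymmetric Mukaiyama–Michael addition of a silyl ketene acetal to an α,β-unsaturated methyl ester under silylium-type IDPi catalysis; the catalyst antipode that directs attack to the Re face of C3 should set the (3R) centre (the future ring C2) next to the new quaternary carbon.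

Step 5
Reactants: 7 dimethyl (3R)-2,2-dimethyl-3-(prop-2-en-1-yl)pentanedioate
Product: 8 (3R)-2,2-dimethyl-3-(prop-2-en-1-yl)pentanedioic acid
Conditions: KOH (6 equiv), EtOH/H2O, 85 °C; then aq. HCl
Reagents that add atoms: potassium hydroxide, [K+].[OH-]
Why: Forcing saponification cleaves both esters, including the hindered α,α-dimethyl one; the stereocentre is β to both carbonyl groups and cannot epimerise.

Step 6
Reactants: 8 (3R)-2,2-dimethyl-3-(prop-2-en-1-yl)pentanedioic acid; 3 [(2Z)-4-hydroxybut-2-en-2-yl]triphenylphosphonium tetrafluoroborate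
Product: 10 (3R)-2,2-dimethyl-5-oxo-3-(prop-2-en-1-yl)-5-{[(2Z)-3-(triphenylphosphonio)but-2-en-1-yl]oxy}pentanoic acid tetrafluoroborate, via cyclic anhydride 9 (not isolated)
Conditions: EDC·HCl (1.1 equiv), CH2Cl2, 0 °C to rt; then 3 (1.0 equiv), DMAP (0.2 equiv), MeCN, rt; aq. NaBF4 wash
Reagents that add atoms: none
Why: Carbodiimide dehydration of the 1,5-diacid gives the six-membered anhydride, which the primary alcohol should open at the unhindered CH2–C=O and not at the neopentyl CMe2–C=O (regioselective anhydride alcoholysis).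

Step 7
Reactants: 10 allyl acid–ester phosphonium salt
Product: 11 (3R)-2,2-dimethyl-5-oxo-3-(2-oxoethyl)-5-{[(2Z)-3-(triphenylphosphonio)but-2-en-1-yl]oxy}pentanoic acid tetrafluoroborate
Conditions: O3, CH2Cl2, −78 °C; then PPh3
Reagents that add atoms: ozone, O=[O+][O-]
Why: Ozonolysis is selective for the electron-rich terminal alkene, the cationic vinylphosphonium alkene being inert to electrophilic ozone.

Step 8
Reactants: 11 acid–aldehyde vinylphosphonium salt
Product: 14 (1R,6R)-9,10,10-trimethyl-3-oxabicyclo[4.3.1]dec-8-en-4-one, via carboxylate inner salt 12 (not isolated), via phosphorus ylide 13 (not isolated)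
Conditions: Cs2CO3 (2 equiv), Ir[dF(CF3)ppy]2(dtbbpy)PF6 (2 mol%), degassed MeCN (2 mM), 450 nm LEDs, 25 °C
Reagents that add atoms: none
Why: Proposed new method: the excited Ir(III) catalyst oxidises carboxylate 12, CO2 is lost, the nucleophilic tertiary radical at C1 adds to C6 of the tethered cationic vinylphosphonium, and Ir(II) reduces the α-phosphonio radical to ylide 13, which olefinates the pendant C4 aldehyde; the closest known reaction types are the intermolecular three-component decarboxylative radical addition/Wittig olefination of carboxylic acids, vinylphosphonium salts and aldehydes, and the classical radical addition to vinylphosphonium salts. The lactone ring closes by a 7-exo-trig radical cyclisation and the carbocycle by a six-membered intramolecular Wittig reaction through an oxaphosphetane, which can only give the endocyclic C4=C5 bond. C2 is carried in from step 4; the new centre C6 must be cis to the C2 arm because only the cis-disubstituted oxepanone can bridge to the bicyclo[4.3.1] skeleton, so a trans radical adduct cannot ring-close and should be lost as polar phosphonium material. Attack at C6 and not C5 is secured by C5 being fully substituted and by the phosphonium polarisation, and the aldehyde is chosen over the lactone carbonyl by its much faster Wittig reaction. High dilution is needed so that cyclisation outruns intermolecular addition, and carbonate keeps the ylide deprotonated.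

Step 9
Reactants: 14 bicyclic lactone
Product: 15 (1R,6R)-9,10,10-trimethyl-3-oxabicyclo[4.3.1]dec-8-en-4-ol (lactol, both anomers)
Conditions: DIBAL-H (1.1 equiv), CH2Cl2, −78 °C; Rochelle salt
Reagents that add atoms: none
Why: Partial reduction of a lactone stops at the aluminium hemiacetal at −78 °C; the isolated ring alkene is inert.

Step 10
Reactants: 15 lactol
Product: 16 ethyl (2E)-4-[(1R,5R)-5-(hydroxymethyl)-4,6,6-trimethylcyclohex-3-en-1-yl]-2-methylbut-2-enoate
Conditions: Ph3P=C(Me)CO2Et (2 equiv), PhMe, 90 °C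
Reagents that add atoms: ethyl 2-(triphenyl-λ5-phosphanylidene)propanoate, CCOC(=O)C(C)=P(c1ccccc1)(c1ccccc1)c1ccccc1
Why: The open hydroxy-aldehyde form of the seven-membered lactol undergoes Wittig olefination with the stabilised ylide, which should give the (E)-trisubstituted enoate and free the C7 alcohol, so cleaving the temporary ring.

Step 11
Reactants: 16 hydroxy enoate
Product: 18 ethyl (2E)-2-methyl-4-{(1R,5R)-4,6,6-trimethyl-5-[(1E)-3-oxobut-1-en-1-yl]cyclohex-3-en-1-yl}but-2-enoate, via aldehyde 17 (not isolated)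
Conditions: IBX (1.5 equiv), Ph3P=CHC(O)Me (2 equiv), DMSO, 25 to 50 °C
Reagents that add atoms: 1-(triphenyl-λ5-phosphanylidene)propan-2-one, CC(=O)C=P(c1ccccc1)(c1ccccc1)c1ccccc1
Why: Tandem IBX oxidation/Wittig olefination traps the enolisable β,γ-unsaturated aldehyde as it forms with a weakly basic stabilised ylide, which should give the (E)-enone without loss of the C6 configuration.

Step 12
Reactants: 18 enone
Product: 19 ethyl (2E)-4-{(1R,5R)-5-[(1E)-3-hydroxy-3-methylpenta-1,4-dien-1-yl]-4,6,6-trimethylcyclohex-3-en-1-yl}-2-methylbut-2-enoate (both carbinol epimers)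
Conditions: CH2=CHMgBr (1.3 equiv), THF, −78 °C
Reagents that add atoms: vinylmagnesium bromide, C=C[Mg]Br
Why: 1,2-Grignard addition to the methyl ketone is much faster at −78 °C than attack on the hindered α-methyl enoate; the new carbinol centre is destroyed in the next step.

Step 13
Reactants: 19 vinyl carbinol
Product: 20 {(2E,4E)-5-[(1R,5R)-5-((2E)-4-ethoxy-3-methyl-4-oxobut-2-en-1-yl)-2,6,6-trimethylcyclohex-2-en-1-yl]-3-methylpenta-2,4-dien-1-yl}triphenylphosphonium bromide
Conditions: Ph3P·HBr (1.05 equiv), MeOH, 0 °C to rt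
Reagents that add atoms: triphenylphosphine hydrobromide, [Br-].c1ccc(cc1)[PH+](c1ccccc1)c1ccccc1
Why: Ionisation of the tertiary bis-allylic alcohol to a pentadienyl cation and capture by PPh3 at the unhindered terminus (allylic transposition, SN1') is the standard entry to carotenoid C15-type Wittig salts and favours the 9E isomer.

Step 14
Reactants: 20 ring phosphonium bromide; 21 (2E,4E,6E)-2,7-dimethylocta-2,4,6-trienedial
Product: 22 ethyl (2E)-2-methyl-4-{(1R,5R)-4,6,6-trimethyl-5-[(1E,3E,5E,7E,9E,11E)-3,7,12-trimethyl-13-oxotrideca-1,3,5,7,9,11-hexaen-1-yl]cyclohex-3-en-1-yl}but-2-enoate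
Conditions: NaOEt (1.1 equiv), 21 (3 equiv), CH2Cl2/EtOH, 0 °C to rt; then I2 (cat.), hexane, daylight
Reagents that add atoms: none
Why: Wittig olefination of the allylic ylide with an excess of the symmetrical dialdehyde should give the mono-adduct, and iodine equilibration converts the new 11Z/11E mixture to all-E.

**Acyclic half**

Step 15
Reactants: 23 dimethyl (R)-malate; 24 1-bromo-3-methylbut-2-ene
Product: 25 dimethyl (2R,3S)-2-hydroxy-3-(3-methylbut-2-en-1-yl)butanedioate
Conditions: LiHMDS (2.2 equiv), THF, −78 to −10 °C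
Reagents that add atoms: none
Why: Fráter–Seebach alkylation of the chelated malate dianion takes the allylic bromide anti to the alkoxide, so the (R)-carbinol centre should set the (3S) centre (the future C2').

Step 16
Reactants: 25 prenylated malate
Product: 26 (3R,4S)-2,5-dimethyl-4-(3-methylbut-2-en-1-yl)hexane-2,3,5-triol
Conditions: MeMgBr (6 equiv), anhydrous CeCl3, THF, −78 to 0 °C
Reagents that add atoms: methylmagnesium bromide, C[Mg]Br
Why: Double Grignard addition converts both esters into dimethyl carbinols; the cerium additive suppresses enolisation of the intermediate methyl ketone, which would epimerise C4.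

Step 17
Reactants: 26 triol
Product: 27 (2R)-2-(2-hydroxypropan-2-yl)-5-methylhex-4-enal
Conditions: NaIO4 (1.5 equiv), THF/pH 7 buffer, 0 °C
Reagents that add atoms: none
Why: Periodate glycol cleavage cuts only the vicinal tertiary/secondary diol, releasing acetone and the α-branched aldehyde under neutral conditions; the 1,3-related tertiary alcohol is untouched.

Step 18
Reactants: 27 hydroxy aldehyde
Product: 28 (2E,4E,6S)-6-(2-hydroxypropan-2-yl)-3,9-dimethyldeca-2,4,8-trienenitrile
Conditions: diethyl (3-cyano-2-methylallyl)phosphonate (1.2 equiv), n-BuLi (1.15 equiv), THF, −78 to 0 °C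
Reagents that add atoms: diethyl [(2E)-3-cyano-2-methylprop-2-en-1-yl]phosphonate, CCOP(=O)(OCC)C/C(C)=C/C#N
Why: Horner–Wadsworth–Emmons olefination with the preformed, weakly basic allylic phosphonate anion is E-selective and should add to the aldehyde faster than it enolises it or deprotonates the tertiary alcohol.

Step 19
Reactants: 28 dienenitrile
Product: 29 (2E,4E,6S)-6-(2-hydroxypropan-2-yl)-3,9-dimethyldeca-2,4,8-trienal
Conditions: DIBAL-H (2.5 equiv), PhMe, −78 °C; then wet silica gel
Reagents that add atoms: water, O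
Why: DIBAL-H reduces the conjugated nitrile to the aluminium aldimine, which hydrolyses to the dienal; one equivalent is consumed by the tertiary alcohol.

Step 20
Reactants: 29 dienal
Product: 30 ethyl (2E,4E,6E,8E,10S)-10-(2-hydroxypropan-2-yl)-3,7,13-trimethyltetradeca-2,4,6,8,12-pentaenoate
Conditions: triethyl 3-methyl-4-phosphonocrotonate (1.3 equiv), LiHMDS (1.25 equiv), THF, −78 to 0 °C
Reagents that add atoms: ethyl (2E)-4-(diethoxyphosphoryl)-3-methylbut-2-enoate, CCOC(=O)/C=C(\C)CP(=O)(OCC)OCC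
Why: A second E-selective Horner–Wadsworth–Emmons reaction with the C5 phosphonate extends the chain to C11' with the methyl group on C9'.

Step 21
Reactants: 30 pentaenoate
Product: 31 (2E,4E,6E,8E,10S)-10-(2-hydroxypropan-2-yl)-3,7,13-trimethyltetradeca-2,4,6,8,12-pentaen-1-ol
Conditions: DIBAL-H (3.5 equiv), CH2Cl2, −78 °C
Reagents that add atoms: none
Why: DIBAL-H reduces the conjugated ester to the allylic alcohol by 1,2-hydride delivery without touching the polyene.

Step 22
Reactants: 31 polyene diol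
Product: 32 [(2E,4E,6E,8E,10S)-10-(2-hydroxypropan-2-yl)-3,7,13-trimethyltetradeca-2,4,6,8,12-pentaen-1-yl]triphenylphosphonium bromide
Conditions: Ph3P·HBr (1.05 equiv), MeOH, 0 °C
Reagents that add atoms: triphenylphosphine hydrobromide, [Br-].c1ccc(cc1)[PH+](c1ccccc1)c1ccccc1
Why: Only the primary polyenylic alcohol ionises under this weakly acidic salt formation; the non-allylic tertiary alcohol and the C10 centre should be unaffected.

**Assembly**

Step 23
Reactants: 22 C25 aldehyde; 32 acyclic phosphonium bromide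
Product: 33 ethyl (2E)-4-[(1R,5R)-5-{(1E,3E,5E,7E,9E,11E,13E,15E,17E,19E,21E,23S)-23-(2-hydroxypropan-2-yl)-3,7,12,16,20,26-hexamethylheptacosa-1,3,5,7,9,11,13,15,17,19,21,25-dodecaen-1-yl}-4,6,6-trimethylcyclohex-3-en-1-yl]-2-methylbut-2-enoate
Conditions: NaOEt (2.2 equiv), CH2Cl2/EtOH, rt; then heptane, 90 °C, N2
Reagents that add atoms: none
Why: Wittig coupling of the polyenyl ylide with the C25 aldehyde forms C11'=C12', and thermal equilibration should convert the Z/E mixture to the all-E polyene; ethoxide matches the ethyl ester and tolerates the free tertiary alcohol.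

Step 24
Reactants: 33 C50 ethyl ester
Product: 34 target, (2E)-4-[(1R,5R)-5-{(1E,3E,5E,7E,9E,11E,13E,15E,17E,19E,21E,23S)-23-(2-hydroxypropan-2-yl)-3,7,12,16,20,26-hexamethylheptacosa-1,3,5,7,9,11,13,15,17,19,21,25-dodecaen-1-yl}-4,6,6-trimethylcyclohex-3-en-1-yl]-2-methylbut-2-en-1-ol
Conditions: DIBAL-H (4 equiv), THF, −78 to −40 °C; Rochelle salt
Reagents that add atoms: none
Why: DIBAL-H reduces the only carbonyl group, the α-methyl enoate, to the (E)-allylic alcohol; polyene, ring alkene and tertiary alcohol are inert.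

**Compound list**

1 | but-2-yn-1-ol | CC#CCO | starting material
2 | (2Z)-3-iodobut-2-en-1-ol | C/C(I)=C/CO | intermediate
3 | [(2Z)-4-hydroxybut-2-en-2-yl]triphenylphosphonium tetrafluoroborate | C/C(=C/CO)[P+](c1ccccc1)(c1ccccc1)c1ccccc1.F[B-](F)(F)F | intermediate
4 | penta-1,4-diene | C=CCC=C | starting material
5 | methyl acrylate | C=CC(=O)OC | starting material
6 | methyl (2E)-hexa-2,5-dienoate | C=CC/C=C/C(=O)OC | intermediate
7 | dimethyl (3R)-2,2-dimethyl-3-(prop-2-en-1-yl)pentanedioate | C=CC[C@H](CC(=O)OC)C(C)(C)C(=O)OC | intermediate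
8 | (3R)-2,2-dimethyl-3-(prop-2-en-1-yl)pentanedioic acid | C=CC[C@H](CC(=O)O)C(C)(C)C(=O)O | intermediate
9 | (4R)-3,3-dimethyl-4-(prop-2-en-1-yl)oxane-2,6-dione | O=C1C[C@@H](CC=C)C(C)(C)C(=O)O1 | intermediate
10 | (3R)-2,2-dimethyl-5-oxo-3-(prop-2-en-1-yl)-5-{[(2Z)-3-(triphenylphosphonio)but-2-en-1-yl]oxy}pentanoic acid tetrafluoroborate | C=CC[C@H](CC(=O)OC/C=C(/C)[P+](c1ccccc1)(c1ccccc1)c1ccccc1)C(C)(C)C(=O)O.F[B-](F)(F)F | intermediate
11 | (3R)-2,2-dimethyl-5-oxo-3-(2-oxoethyl)-5-{[(2Z)-3-(triphenylphosphonio)but-2-en-1-yl]oxy}pentanoic acid tetrafluoroborate | O=CC[C@H](CC(=O)OC/C=C(/C)[P+](c1ccccc1)(c1ccccc1)c1ccccc1)C(C)(C)C(=O)O.F[B-](F)(F)F | intermediate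
12 | (3R)-2,2-dimethyl-5-oxo-3-(2-oxoethyl)-5-{[(2Z)-3-(triphenylphosphonio)but-2-en-1-yl]oxy}pentanoate (inner salt) | O=CC[C@H](CC(=O)OC/C=C(/C)[P+](c1ccccc1)(c1ccccc1)c1ccccc1)C(C)(C)C(=O)[O-] | intermediate
13 | (4R,6R)-5,5-dimethyl-4-(2-oxoethyl)-6-[1-(triphenyl-λ5-phosphanylidene)ethyl]oxepan-2-one | O=C1C[C@@H](CC=O)C(C)(C)[C@H](CO1)C(C)=P(c1ccccc1)(c1ccccc1)c1ccccc1 | intermediate
14 | (1R,6R)-9,10,10-trimethyl-3-oxabicyclo[4.3.1]dec-8-en-4-one | O=C1C[C@H]2CC=C(C)[C@@H](CO1)C2(C)C | intermediate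
15 | (1R,6R)-9,10,10-trimethyl-3-oxabicyclo[4.3.1]dec-8-en-4-ol | OC1C[C@H]2CC=C(C)[C@@H](CO1)C2(C)C | intermediate
16 | ethyl (2E)-4-[(1R,5R)-5-(hydroxymethyl)-4,6,6-trimethylcyclohex-3-en-1-yl]-2-methylbut-2-enoate | OC[C@@H]1C(C)=CC[C@H](C/C=C(\C)C(=O)OCC)C1(C)C | intermediate
17 | ethyl (2E)-4-[(1R,5R)-5-formyl-4,6,6-trimethylcyclohex-3-en-1-yl]-2-methylbut-2-enoate | O=C[C@@H]1C(C)=CC[C@H](C/C=C(\C)C(=O)OCC)C1(C)C | intermediate
18 | ethyl (2E)-2-methyl-4-{(1R,5R)-4,6,6-trimethyl-5-[(1E)-3-oxobut-1-en-1-yl]cyclohex-3-en-1-yl}but-2-enoate | CC(=O)/C=C/[C@@H]1C(C)=CC[C@H](C/C=C(\C)C(=O)OCC)C1(C)C | intermediate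
19 | ethyl (2E)-4-{(1R,5R)-5-[(1E)-3-hydroxy-3-methylpenta-1,4-dien-1-yl]-4,6,6-trimethylcyclohex-3-en-1-yl}-2-methylbut-2-enoate | C=CC(C)(O)/C=C/[C@@H]1C(C)=CC[C@H](C/C=C(\C)C(=O)OCC)C1(C)C | intermediate
20 | {(2E,4E)-5-[(1R,5R)-5-((2E)-4-ethoxy-3-methyl-4-oxobut-2-en-1-yl)-2,6,6-trimethylcyclohex-2-en-1-yl]-3-methylpenta-2,4-dien-1-yl}triphenylphosphonium bromide | c1ccc(cc1)[P+](c1ccccc1)(c1ccccc1)C/C=C(C)/C=C/[C@@H]1C(C)=CC[C@H](C/C=C(\C)C(=O)OCC)C1(C)C.[Br-] | intermediate
21 | (2E,4E,6E)-2,7-dimethylocta-2,4,6-trienedial | O=C/C(C)=C/C=C/C=C(C)/C=O | starting material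
22 | ethyl (2E)-2-methyl-4-{(1R,5R)-4,6,6-trimethyl-5-[(1E,3E,5E,7E,9E,11E)-3,7,12-trimethyl-13-oxotrideca-1,3,5,7,9,11-hexaen-1-yl]cyclohex-3-en-1-yl}but-2-enoate | O=C/C(C)=C/C=C/C=C(C)/C=C/C=C(C)/C=C/[C@@H]1C(C)=CC[C@H](C/C=C(\C)C(=O)OCC)C1(C)C | intermediate
23 | dimethyl (R)-malate | COC(=O)C[C@@H](O)C(=O)OC | starting material
24 | 1-bromo-3-methylbut-2-ene | CC(C)=CCBr | starting material
25 | dimethyl (2R,3S)-2-hydroxy-3-(3-methylbut-2-en-1-yl)butanedioate | CC(C)=CC[C@@H]([C@@H](O)C(=O)OC)C(=O)OC | intermediate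
26 | (3R,4S)-2,5-dimethyl-4-(3-methylbut-2-en-1-yl)hexane-2,3,5-triol | CC(C)=CC[C@@H]([C@@H](O)C(C)(C)O)C(C)(C)O | intermediate
27 | (2R)-2-(2-hydroxypropan-2-yl)-5-methylhex-4-enal | CC(C)=CC[C@@H](C=O)C(C)(C)O | intermediate
28 | (2E,4E,6S)-6-(2-hydroxypropan-2-yl)-3,9-dimethyldeca-2,4,8-trienenitrile | CC(C)=CC[C@@H](/C=C/C(C)=C/C#N)C(C)(C)O | intermediate
29 | (2E,4E,6S)-6-(2-hydroxypropan-2-yl)-3,9-dimethyldeca-2,4,8-trienal | CC(C)=CC[C@@H](/C=C/C(C)=C/C=O)C(C)(C)O | intermediate
30 | ethyl (2E,4E,6E,8E,10S)-10-(2-hydroxypropan-2-yl)-3,7,13-trimethyltetradeca-2,4,6,8,12-pentaenoate | CC(C)=CC[C@@H](/C=C/C(C)=C/C=C/C(C)=C/C(=O)OCC)C(C)(C)O | intermediate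
31 | (2E,4E,6E,8E,10S)-10-(2-hydroxypropan-2-yl)-3,7,13-trimethyltetradeca-2,4,6,8,12-pentaen-1-ol | CC(C)=CC[C@@H](/C=C/C(C)=C/C=C/C(C)=C/CO)C(C)(C)O | intermediate
32 | [(2E,4E,6E,8E,10S)-10-(2-hydroxypropan-2-yl)-3,7,13-trimethyltetradeca-2,4,6,8,12-pentaen-1-yl]triphenylphosphonium bromide | CC(C)=CC[C@@H](/C=C/C(C)=C/C=C/C(C)=C/C[P+](c1ccccc1)(c1ccccc1)c1ccccc1)C(C)(C)O.[Br-] | intermediate
33 | ethyl (2E)-4-[(1R,5R)-5-{(1E,3E,5E,7E,9E,11E,13E,15E,17E,19E,21E,23S)-23-(2-hydroxypropan-2-yl)-3,7,12,16,20,26-hexamethylheptacosa-1,3,5,7,9,11,13,15,17,19,21,25-dodecaen-1-yl}-4,6,6-trimethylcyclohex-3-en-1-yl]-2-methylbut-2-enoate | CC(C)=CC[C@@H](/C=C/C(C)=C/C=C/C(C)=C/C=C/C(C)=C/C=C/C=C(C)/C=C/C=C(C)/C=C/[C@@H]1C(C)=CC[C@H](C/C=C(\C)C(=O)OCC)C1(C)C)C(C)(C)O | intermediate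
34 | (2E)-4-[(1R,5R)-5-{(1E,3E,5E,7E,9E,11E,13E,15E,17E,19E,21E,23S)-23-(2-hydroxypropan-2-yl)-3,7,12,16,20,26-hexamethylheptacosa-1,3,5,7,9,11,13,15,17,19,21,25-dodecaen-1-yl}-4,6,6-trimethylcyclohex-3-en-1-yl]-2-methylbut-2-en-1-ol | CC(C)=CC[C@@H](/C=C/C(C)=C/C=C/C(C)=C/C=C/C(C)=C/C=C/C=C(C)/C=C/C=C(C)/C=C/[C@@H]1C(C)=CC[C@H](C/C=C(\C)CO)C1(C)C)C(C)(C)O | target

**Totals**

Total step count: 24. Longest linear sequence: 14 steps (steps 3 to 14, then 23 and 24).

**Steps most likely to fail**

1. Step 8 (bears the label "Proposed new method:"). The 7-exo radical cyclisation may be outrun by intermolecular addition to a second vinylphosphonium or by 1,6-hydrogen transfer from the allylic OCH2 group, and the ylide may be protonated before it olefinates. The fallback separates the two bond formations and uses only known reactions, setting out from 11 and returning at 14. Acid 11 is esterified with N-hydroxyphthalimide (DIC, cat. DMAP) to the N-acyloxyphthalimide of 11, F1. Reductive photoredox decarboxylation under tertiary-radical Giese conditions (Ru(bpy)3Cl2, Hantzsch ester, iPr2NEt, blue light) then closes the lactone by the long-known radical addition to a vinylphosphonium salt and ends by hydrogen transfer, giving the isolable (4R,6R)-5,5-dimethyl-4-(2-oxoethyl)-6-[1-(triphenylphosphonio)ethyl]oxepan-2-one tetrafluoroborate, F2. A conventional base-induced intramolecular Wittig reaction of this ω-formyl phosphonium salt (KOtBu, THF, 0 °C, high dilution) gives 14.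

2. Step 4. Enantiofacial discrimination of an unbranched aliphatic enoate may be insufficient, and the acidic catalyst may move the skipped diene into conjugation. The fallback replaces catalyst control by classical resolution, setting out from 6 and returning at 8. Enoate 6 is treated with the same silyl ketene acetal and TiCl4 (CH2Cl2, −78 °C, achiral Mukaiyama–Michael addition) to give racemic dimethyl 2,2-dimethyl-3-(prop-2-en-1-yl)pentanedioate, F3. Saponification as in step 5 gives racemic 2,2-dimethyl-3-(prop-2-en-1-yl)pentanedioic acid, F4. Crystallisation of the 1-phenylethylammonium salt of the (3R)-acid, F5 (the amine is used as the enantiomer that makes this salt the less soluble one), and acidification return 8.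

3. Step 11. Enolisation of the β,γ-unsaturated, α-branched aldehyde may epimerise C6 or move the ring double bond into conjugation before the slow Wittig reaction of the hindered formyl group. The fallback builds the enone by cross-coupling under non-basic conditions, setting out from 16 and returning at 18. Alcohol 16 is oxidised with buffered Dess–Martin periodinane to aldehyde 17, which is isolated. Takai olefination (CrCl2, CHI3, THF, 0 °C) gives ethyl (2E)-4-{(1R,5R)-5-[(E)-2-iodoethenyl]-4,6,6-trimethylcyclohex-3-en-1-yl}-2-methylbut-2-enoate, F6. Stille coupling with tributyl(1-ethoxyvinyl)stannane (Pd(PPh3)4, PhMe, 80 °C) gives ethyl (2E)-4-{(1R,5R)-5-[(1E)-3-ethoxybuta-1,3-dien-1-yl]-4,6,6-trimethylcyclohex-3-en-1-yl}-2-methylbut-2-enoate, F7, whose enol ether is hydrolysed with dilute aqueous HCl to 18.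

Further compounds
F1 | step 8 | 1,3-dioxoisoindolin-2-yl (3R)-2,2-dimethyl-5-oxo-3-(2-oxoethyl)-5-{[(2Z)-3-(triphenylphosphonio)but-2-en-1-yl]oxy}pentanoate tetrafluoroborate | O=CC[C@H](CC(=O)OC/C=C(/C)[P+](c1ccccc1)(c1ccccc1)c1ccccc1)C(C)(C)C(=O)ON1C(=O)c2ccccc2C1=O.F[B-](F)(F)F
F2 | step 8 | (4R,6R)-5,5-dimethyl-4-(2-oxoethyl)-6-[1-(triphenylphosphonio)ethyl]oxepan-2-one tetrafluoroborate | O=C1C[C@@H](CC=O)C(C)(C)[C@H](CO1)C(C)[P+](c1ccccc1)(c1ccccc1)c1ccccc1.F[B-](F)(F)F
F3 | step 4 | racemic dimethyl 2,2-dimethyl-3-(prop-2-en-1-yl)pentanedioate | C=CCC(CC(=O)OC)C(C)(C)C(=O)OC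
F4 | step 4 | racemic 2,2-dimethyl-3-(prop-2-en-1-yl)pentanedioic acid | C=CCC(CC(=O)O)C(C)(C)C(=O)O
F5 | step 4 | 1-phenylethylammonium salt of (3R)-2,2-dimethyl-3-(prop-2-en-1-yl)pentanedioic acid (the structure does not show the hand of the amine) | C=CC[C@H](CC(=O)O)C(C)(C)C(=O)O.CC(N)c1ccccc1
F6 | step 11 | ethyl (2E)-4-{(1R,5R)-5-[(E)-2-iodoethenyl]-4,6,6-trimethylcyclohex-3-en-1-yl}-2-methylbut-2-enoate | I/C=C/[C@@H]1C(C)=CC[C@H](C/C=C(\C)C(=O)OCC)C1(C)C
F7 | step 11 | ethyl (2E)-4-{(1R,5R)-5-[(1E)-3-ethoxybuta-1,3-dien-1-yl]-4,6,6-trimethylcyclohex-3-en-1-yl}-2-methylbut-2-enoate | CCOC(=C)/C=C/[C@@H]1C(C)=CC[C@H](C/C=C(\C)C(=O)OCC)C1(C)C
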